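## Structural features

The target is a diester of a cyclopentane core. The core is numbered here C1 (bears the CH2O group), C2 (methyl), C3 (oxygen), C4 (CH2) and C5 (bears CH(CH2OH)2). The primary C1–CH2–O and the secondary C3–O oxygens each carry the same (3S,4E)-4-formyl-3-(2-oxoethyl)hex-4-enoyl chain. The ring stereocentres C5, C1, C2 and C3 are contiguous and all-trans (1S,2R,3R,5R), so the C1 side chain and the C3 oxygen are cis to each other. Each acyl chain has one further stereocentre, flanked by an E-ethylidene enal and a CH2CHO group. The arms are the fragile part: each is a 1,5-dialdehyde prone to aldol reactions, hydration and acetal formation with the free 1,3-diol, and the ester links exclude strong base, hydride and strong acid late in the route. The real difficulty is to set four adjacent centres on a small ring while keeping three primary and one secondary hydroxyl apart, and to deliver two dialdehyde acid units in a masked form that is opened last. The arm acid is the secoiridoid part of oleuropein without its methoxycarbonyl group and glucose, so its stereocentre and alkene geometry can be taken from that glycoside. The key step exploits that the ten core carbons are a ring-contracted p-menthane: C5 with its three-carbon branch is C4 of (R)-limonene with its isopropenyl group, and the C1/C2 pair is what an aldol condensation between an aldehyde α-carbon and a methyl ketone of the opened limonene ring produces.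

## Logic of the disconnections

**25 ⇒ 23.** No skeletal bond is cut. In each arm the two aldehyde carbons are reconnected through oxygen into a dihydropyran bearing a CO2Me group and a glucosyl acetal. The dialdehydes could not survive esterification or deprotection, so they are hidden until the end. The gain is that arm stereocentre and E-alkene are not made at all. The forward step must break two C–CO2Me bonds and two glycosidic acetals under neutral conditions that leave four carboxylic ester links intact.

**23 ⇒ 22 ⇒ 17 + 2 × 21.** The two acyl C–O bonds at C3–O and C1–CH2–O are cut, after the 1,3-diol has been put back under its isopropylidene ketal. Both acyl groups are identical, so one acid serves twice and the route becomes convergent. The forward acylation must reach a secondary hydroxyl flanked by a methyl-bearing carbon, and the ketal must later come off without ionising the glycosidic acetals.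

**21 ⇒ 19 ⇒ 18.** The acyl C–O bond to the phenethyl alcohol of 18 is cut and the four sugar acetates are removed. This traces the masked arm acid to a commercial glycoside in two operations. The forward hydrolysis must distinguish the aliphatic ester from the conjugated methyl ester.

**17 ⇒ 15 (through 16).** The C1–CH2OH group is taken back to a formyl group with inverted C1. An aldehyde at C1 makes this centre correctable by enolisation, and the cis C3 hydroxyl can trap the correct epimer. The forward step must epimerise completely before the hydride is added.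

**15 ⇒ 14.** The C1–H and C2–H bonds are removed to give the C1=C2 enal. Two stereocentres are thereby reduced to one controlling element, the C3 hydroxyl. The forward hydrogenation must deliver hydrogen to a tetrasubstituted, electron-poor alkene from the hydroxyl face.

**14 ⇒ 12 ⇒ 11.** The C3–O bond is cut. This leaves an enal with a single stereocentre, which is the product of the key step. The forward oxidation must be γ-selective on the ring side and must occur trans to the C5 substituent.

**11 ⇒ 9.** The C1=C2 bond is cut (key disconnection), which opens the cyclopentene to a 1,6-keto aldehyde. The forward step must make the aldehyde α-carbon the nucleophile and the ketone the electrophile, not the reverse.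

**9 ⇒ 7.** The formyl carbon and the ketone carbon are rejoined as a ring C=C, which reveals a 1-methylcyclohexene. The forward cleavage needs the ring alkene to be the only alkene present.

**7 ⇒ 6 ⇒ 4 ⇒ 1.** The ketal is removed and the two C–O bonds of the 1,3-diol are cut in turn, back to the isopropenyl group of 1. Both oxygens enter at carbons that become equivalent, so no new stereocentre has to be controlled. The forward steps must select the isopropenyl methyl for metalation and the 1,1-disubstituted alkene for hydroboration.

## Other disconnections considered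

**Alternative 1:** The cut is the bond between the ester α-carbon and the arm stereocentre in each arm (two C–C bonds, no ring). In the forward sense the bis(allyl malonate) of 17, A1, would add twice to (2E,4E)-4-(dimethoxymethyl)hexa-2,4-dienal A2, activated as its iminium ion by a chiral prolinol silyl ether, to give the twofold adduct A3. Deallylation and decarboxylation with a zerovalent palladium catalyst and mild acetal hydrolysis would follow.
- In its favour: it is two-directional, needs no natural glycoside, lets the catalyst choose the arm configuration, and ends without heating to 150 °C.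
- Against it here: the β-carbon of A2 is next to a branched γ-carbon, so 1,6-addition and slow 1,4-addition are real concerns. Two catalyst-controlled events on one molecule multiply any shortfall in selectivity into diastereomers that differ only at remote centres. The product aldehydes can re-enter enamine chemistry, and dienamine formation could scramble the ethylidene geometry.
- Comparison: structurally the chosen plan takes the arm centre and alkene from 18 as fixed elements, where this alternative must create them. Mechanistically, iminium conjugate addition is set against a chloride dealkylation/decarboxylation cascade. On step count it is longer, since A2 and A1 must be made and three unmasking operations follow, and it still needs 17, so the core work is unchanged. It is the better plan on mildness of the end game and on freedom to vary the arm configuration.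

**Alternative 2:** The cut is the ring bond C1–C5. In the forward sense the open-chain aldehyde dimethyl 2-[(3R,4R)-3-(tert-butyldimethylsilyloxy)-4-methyl-6-oxohexylidene]malonate A4 would cyclise through its enamine onto the alkylidene malonate (5-exo-trig Michael) to the all-trans cyclopentane A5.
- In its favour: the C3 oxygen and C2 methyl are in place before the ring closes, the CH(CH2OH)2 group arrives as a malonate, and the formyl centre can be corrected by epimerisation.
- Against it here: A4 needs two adjacent stereocentres from reagent-controlled asymmetric synthesis, likely six to eight steps. C5 is then set irreversibly by a catalyst that must cooperate with the existing centres.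
- Comparison: structurally it is better at C3, because the oxygen is never introduced by a diastereoselective oxidation, and it avoids the hydrogenation/epimerisation sequence. The chosen plan is better at C5, which comes from the chiral pool and cannot be mis-set. Mechanistically both are amine-catalysed 5-exo closures through an aldehyde enamine, but the chosen one creates no stereocentre and therefore has nothing to control. After ring closure the two plans are about equal in length (roughly three steps against four to 17). Before it, the chosen plan is clearly shorter.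

**Alternative 3:** The cuts are the exocyclic bonds C1–CH2 and C2–CH3. In the forward sense (R)-4-(2,2-dimethyl-1,3-dioxan-5-yl)cyclopent-2-en-1-one A6 would undergo conjugate addition of an alkoxysilylmethyl Grignard reagent with a monovalent copper catalyst (CuBr·SMe2). Capture of the enolate by a methyl halide would give ketone A7. Ketone reduction and oxidation of the C–Si bond (Tamao–Fleming type) would lead to 17.
- In its favour: two substituents and two stereocentres are installed in one flask, trans,trans by relay from C5, and the hydroxymethyl group is masked robustly.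
- Against it here: A6 needs an enantioselective synthesis of its own. Alkylation of cyclopentanone enolates after conjugate addition is prone to proton exchange and over-alkylation. The C3 alcohol must arise from hydride attack on the face that carries the neighbouring methyl group, against the intrinsic preference, so an equilibrating reduction or an inversion would be needed.
- Comparison: structurally it is better at C1 and C2, which need no epimerisation. It is weaker at C3, which the chosen plan uses as the control element for C2. Mechanistically, organocopper addition and enolate alkylation are set against an aldol condensation with no stereochemical demand. On step count it is comparable after the key step and longer before it.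

Key step: step 5

Remark on configuration: C4 of 1 becomes C5 of the target with its substituents in the same spatial order (isopropenyl → CH(CH2OH)2, C3 → C1, C5 → C4), so the R enantiomer of limonene is the correct one and no structure needed correction. The descriptor changes in 11, 12, 14 and 15 (5S) come only from changed priorities.

Assumption: the enol ether geometry of 12 and the new centres of 5, 8, 10 and the lactol carbon of 16 are inconsequential mixtures, and the target is taken as the open bis-dialdehyde form.

## Route

Step 1
Reactants: 1 (R)-(+)-limonene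
Product: 4 2-[(1R)-4-methylcyclohex-3-en-1-yl]prop-2-en-1-ol, via allyllithium 2 (not isolated), via allylboronate 3 (not isolated)
Conditions: n-BuLi, TMEDA, hexane, rt; B(OMe)3, Et2O, −78 °C → rt; NaOH, H2O2 (30%), 0 °C → rt
Reagents that add atoms: hydrogen peroxide, OO (the hydroxyl oxygen; n-BuLi and B(OMe)3 leave atoms only in 2 and 3)
Why: Allylic lithiation by n-BuLi·TMEDA removes a proton from the isopropenyl methyl group, and the resulting 2-substituted allyl anion has two equivalent CH2 termini, so borylation is unambiguous. Alkaline H2O2 oxidises the C–B bond by 1,2-migration to the primary allylic alcohol, and the ring stereocentre is not touched.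

Step 2
Reactants: 4 2-[(1R)-4-methylcyclohex-3-en-1-yl]prop-2-en-1-ol
Product: 6 2-[(1R)-4-methylcyclohex-3-en-1-yl]propane-1,3-diol, via bis-boron adduct 5 (not isolated)
Conditions: 9-BBN (2.3 equiv), THF, 0 °C → rt; NaOH, H2O2 (30%), 0 °C → rt
Reagents that add atoms: hydrogen peroxide, OO (the new hydroxyl oxygen; 9-BBN leaves atoms only in 5)
Why: Hydroboration–oxidation: one equivalent of 9-BBN is taken up by the hydroxyl group and the second adds anti-Markovnikov to the 1,1-disubstituted alkene, which reacts far faster with this bulky borane than the trisubstituted ring alkene. The transient centre between the two CH2 groups vanishes when both become CH2OH.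

Step 3
Reactants: 6 2-[(1R)-4-methylcyclohex-3-en-1-yl]propane-1,3-diol
Product: 7 2,2-dimethyl-5-[(1R)-4-methylcyclohex-3-en-1-yl]-1,3-dioxane
Conditions: Me2C(OMe)2, PPTS (cat.), acetone, rt
Reagents that add atoms: 2,2-dimethoxypropane, COC(C)(C)OC
Why: Acid-catalysed transacetalisation closes the six-membered 1,3-dioxane. The isopropylidene ketal has no acetal C–H bond (inert to ozone), adds no stereocentre and tolerates the amine, peracid, hydrogenation and hydride steps that follow.

Step 4
Reactants: 7 2,2-dimethyl-5-[(1R)-4-methylcyclohex-3-en-1-yl]-1,3-dioxane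
Product: 9 (3R)-3-(2,2-dimethyl-1,3-dioxan-5-yl)-6-oxoheptanal, via ozonide 8 (not isolated)
Conditions: O3, CH2Cl2, −78 °C; Me2S, −78 °C → rt; used crude
Reagents that add atoms: ozone, [O-][O+]=O
Why: Ozonolysis with reductive work-up: cycloaddition, cycloreversion and recombination give the ozonide, which Me2S reduces to the methyl ketone and the aldehyde. The ring alkene is the only C=C left, and the stereocentre ends up β to the aldehyde, where it cannot enolise.

Step 5
Reactants: 9 (3R)-3-(2,2-dimethyl-1,3-dioxan-5-yl)-6-oxoheptanal
Product: 11 (5S)-5-(2,2-dimethyl-1,3-dioxan-5-yl)-2-methylcyclopent-1-ene-1-carbaldehyde, via aldol 10 (not isolated)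
Conditions: piperidine (0.3 equiv), AcOH (0.3 equiv), toluene (0.05 M), 4 Å MS, rt → 50 °C
Reagents that add atoms: none
Why: Piperidine condenses reversibly with the unhindered aldehyde of 9 much faster than with the methyl ketone, so the only enamine present is the one at the aldehyde α-carbon. That carbon adds to the ketone carbonyl, activated by the acetic acid, and iminium hydrolysis gives aldol 10; this is a 5-(enolexo)-exo-trig closure, the favoured mode for five-membered aldol rings. Loss of water by an E1cB pathway through the enamine or iminium then gives the fully substituted conjugated enal 11, the thermodynamic sink. The closest known reaction type is the amine-salt-catalysed intramolecular aldol condensation of 1,6-keto aldehydes from ozonolysis of 1-methylcyclohexenes, which is established for the parent limonene-derived keto aldehyde. No stereocentre is created: both new sp3 centres of 10 are erased on dehydration, and the dioxanyl-bearing carbon is β to the aldehyde and not enolisable. The selectivity needed is between this mode and attack of the ketone α-methylene on the aldehyde, which would give a 1-acetylcyclopentene; enamine catalysis in place of enolate chemistry secures it. The ketal is inert to the weakly acidic buffer, and dilution suppresses intermolecular condensation.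

Step 6
Reactants: 11 (5S)-5-(2,2-dimethyl-1,3-dioxan-5-yl)-2-methylcyclopent-1-ene-1-carbaldehyde
Product: 12 triethyl{[(5S)-5-(2,2-dimethyl-1,3-dioxan-5-yl)-2-methylcyclopent-2-en-1-ylidene]methoxy}silane
Conditions: TESOTf (1.2 equiv), Et3N (2.5 equiv), CH2Cl2, −78 → 0 °C; non-aqueous work-up
Reagents that add atoms: triethylsilyl trifluoromethanesulfonate, CC[Si](CC)(CC)OS(=O)(=O)C(F)(F)F
Why: Soft enolisation: O-silylation of the enal gives an oxocarbenium ion that Et3N deprotonates at the γ-position. Removal of a ring C3 proton gives the more substituted endocyclic diene, favoured over the exocyclic methylene isomer under these reversible conditions. At low temperature with excess amine the ketal should not be opened by the silyl triflate.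

Step 7
Reactants: 12 triethyl{[(5S)-5-(2,2-dimethyl-1,3-dioxan-5-yl)-2-methylcyclopent-2-en-1-ylidene]methoxy}silane
Product: 14 (3R,5S)-5-(2,2-dimethyl-1,3-dioxan-5-yl)-3-hydroxy-2-methylcyclopent-1-ene-1-carbaldehyde, via epoxide 13 (not isolated)
Conditions: mCPBA (1.05 equiv), NaHCO3, CH2Cl2, −40 → 0 °C; then Et3N·3HF, THF, 0 °C
Reagents that add atoms: 3-chloroperoxybenzoic acid, OOC(=O)c1cccc(Cl)c1
Why: Vinylogous Rubottom oxidation: the peracid epoxidises the electron-rich ring C2=C3 bond of the 1-silyloxydiene, where the HOMO coefficient is largest, and the silyl enol ether then opens the epoxide to the γ-oxygenated enal, with fluoride removing silicon. The oxidant should approach the nearly flat diene from the face opposite the dioxanyl group on C5, which places the C3 oxygen trans to it (3R).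

Step 8
Reactants: 14 (3R,5S)-5-(2,2-dimethyl-1,3-dioxan-5-yl)-3-hydroxy-2-methylcyclopent-1-ene-1-carbaldehyde
Product: 15 (1R,2R,3R,5S)-5-(2,2-dimethyl-1,3-dioxan-5-yl)-3-hydroxy-2-methylcyclopentane-1-carbaldehyde
Conditions: H2 (10 bar), [Ir(cod)(PCy3)(py)]PF6 (5–10 mol%), CH2Cl2, rt
Reagents that add atoms: none
Why: Hydroxyl-directed homogeneous hydrogenation: the cationic monovalent iridium complex binds the allylic C3 hydroxyl and delivers both hydrogens to the tetrasubstituted C1=C2 bond from the hydroxyl face, which is also the face away from the C5 substituent. This sets C2 with the methyl trans to the hydroxyl (correct) and C1 with the formyl group cis to the methyl (corrected in step 9).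

Step 9
Reactants: 15 (1R,2R,3R,5S)-5-(2,2-dimethyl-1,3-dioxan-5-yl)-3-hydroxy-2-methylcyclopentane-1-carbaldehyde
Product: 17 (1R,2R,3S,4R)-4-(2,2-dimethyl-1,3-dioxan-5-yl)-3-(hydroxymethyl)-2-methylcyclopentan-1-ol, via bridged lactol 16 (not isolated)
Conditions: K2CO3 (0.5 equiv), MeOH, rt; then NaBH4, 0 °C
Reagents that add atoms: none
Why: Base-mediated epimerisation at C1, the only enolisable centre, relieves three contiguous cis substituents. The epimer with the formyl group trans to both neighbours is also the only one able to close the bridged lactol with the cis C3 hydroxyl, which drains the equilibrium. NaBH4 then reduces the lactol through its open hydroxy aldehyde form without touching a stereocentre.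

Step 10
Reactants: 18 oleuropein
Product: 19 oleoside 11-methyl ester (2-[(2S,3E,4S)-3-ethylidene-2-(β-D-glucopyranosyloxy)-5-(methoxycarbonyl)-3,4-dihydro-2H-pyran-4-yl]acetic acid)
Conditions: NaOH (aq., 3 equiv), H2O, 0 °C → rt, Ar; then HCl to pH 3
Reagents that add atoms: sodium hydroxide, [Na+].[OH-]
Why: Chemoselective saponification: hydroxide cleaves the unhindered aliphatic phenethyl ester, whereas the methyl ester is a vinylogous carbonate deactivated by the ring oxygen and by the charge of the carboxylate already formed. Exclusion of air prevents oxidation of the released catecholate.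

Step 11
Reactants: 19 oleoside 11-methyl ester
Product: 21 2′,3′,4′,6′-tetra-O-acetyloleoside 11-methyl ester (free 7-carboxylic acid), via mixed anhydride 20 (not isolated)
Conditions: Ac2O, pyridine, DMAP (cat.), 0 °C → rt; then H2O, THF, rt
Reagents that add atoms: acetic anhydride, CC(=O)OC(C)=O
Why: Pyridine/DMAP-catalysed O-acetylation of the four glucose hydroxyls. The carboxylic acid is partly converted into the mixed anhydride, which the aqueous quench hydrolyses back to the acid. The acetates prevent self-esterification in step 12.

Step 12
Reactants: 17 (1R,2R,3S,4R)-4-(2,2-dimethyl-1,3-dioxan-5-yl)-3-(hydroxymethyl)-2-methylcyclopentan-1-ol; 21 2′,3′,4′,6′-tetra-O-acetyloleoside 11-methyl ester (2.4 equiv)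
Product: 22 bis-ester acetonide (17 acylated at C3–O and at C1–CH2–O by the acyl group of 21)
Conditions: EDC·HCl (3 equiv), DMAP (0.5 equiv), CH2Cl2, 0 °C → rt
Reagents that add atoms: none
Why: Carbodiimide esterification with DMAP acyl transfer (Steglich conditions) acylates the primary and the secondary hydroxyl with the same acid. The acid has no α-stereocentre, so activation cannot epimerise the arm centre. Ketal, acetates, enol ether and glycosidic acetal are inert.

Step 13
Reactants: 22 bis-ester acetonide
Product: 23 bis-ester diol (22 with the free CH(CH2OH)2 group)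
Conditions: AcOH/H2O/THF (3:1:1), 40 °C
Reagents that add atoms: none
Why: Mild acid hydrolysis of the isopropylidene ketal. The glycosidic acetals ionise far more slowly, because one oxygen belongs to a vinylogous carbonate and the other to a peracetylated sugar, and the esters are inert to aqueous acetic acid.

Step 14
Reactants: 23 bis-ester diol
Product: 25 {(1S,2R,3R,5R)-5-(1,3-dihydroxypropan-2-yl)-2-methyl-3-{[(3S,4E)-4-formyl-3-(2-oxoethyl)hex-4-enoyl]oxy}cyclopentyl}methyl (3S,4E)-4-formyl-3-(2-oxoethyl)hex-4-enoate, via bis-enol-ether glucoside 24 (not isolated)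
Conditions: NaCl (6 equiv), DMSO/H2O (20:1), 150 °C, Ar
Reagents that add atoms: water, O
Why: Krapcho dealkoxycarbonylation: chloride removes each ester methyl by SN2, the β-alkoxyacrylic acid decarboxylates in hot wet DMSO to the enol ether, and hydration of the enol ether unravels the mixed acetal, expelling tetra-O-acetylglucose and leaving both aldehydes of each arm. The reaction type is established for oleoside-type methyl esters that carry an alkyl ester side chain. The arm stereocentre and the E-ethylidene take part in no bond-forming event, and ordinary esters resist chloride.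

## Compound list

1 | (R)-(+)-limonene | CC1=CC[C@@H](CC1)C(C)=C | starting material
2 | 2-[(1R)-4-methylcyclohex-3-en-1-yl]allyllithium | CC1=CC[C@@H](CC1)C(=C)C[Li] | intermediate (not isolated)
3 | dimethyl {2-[(1R)-4-methylcyclohex-3-en-1-yl]prop-2-en-1-yl}boronate | CC1=CC[C@@H](CC1)C(=C)CB(OC)OC | intermediate (not isolated)
4 | 2-[(1R)-4-methylcyclohex-3-en-1-yl]prop-2-en-1-ol | CC1=CC[C@@H](CC1)C(=C)CO | intermediate
5 | O,C-bis(9-borabicyclo[3.3.1]nonan-9-yl) adduct of 4 (epimers at the side-chain CH) | CC1=CC[C@@H](CC1)C(COB2C3CCCC2CCC3)CB4C5CCCC4CCC5 | intermediate (not isolated)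
6 | 2-[(1R)-4-methylcyclohex-3-en-1-yl]propane-1,3-diol | CC1=CC[C@@H](CC1)C(CO)CO | intermediate
7 | 2,2-dimethyl-5-[(1R)-4-methylcyclohex-3-en-1-yl]-1,3-dioxane | CC1=CC[C@@H](CC1)C2COC(C)(C)OC2 | intermediate
8 | ozonide (1,2,4-trioxolane) of 7, diastereomer mixture | CC12CC[C@H](CC(OO1)O2)C3COC(C)(C)OC3 | intermediate (not isolated)
9 | (3R)-3-(2,2-dimethyl-1,3-dioxan-5-yl)-6-oxoheptanal | O=CC[C@@H](CCC(C)=O)C1COC(C)(C)OC1 | intermediate
10 | (5S)-5-(2,2-dimethyl-1,3-dioxan-5-yl)-2-hydroxy-2-methylcyclopentane-1-carbaldehyde, mixture at C1 and C2 | O=CC1C(C)(O)CC[C@H]1C2COC(C)(C)OC2 | intermediate (not isolated)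
11 | (5S)-5-(2,2-dimethyl-1,3-dioxan-5-yl)-2-methylcyclopent-1-ene-1-carbaldehyde | O=CC1=C(C)CC[C@H]1C2COC(C)(C)OC2 | intermediate
12 | triethyl{[(5S)-5-(2,2-dimethyl-1,3-dioxan-5-yl)-2-methylcyclopent-2-en-1-ylidene]methoxy}silane | CC[Si](CC)(CC)OC=C1C(C)=CC[C@H]1C2COC(C)(C)OC2 | intermediate
13 | 2,3-epoxide of 12, oxirane on the face opposite the dioxanyl group | CC[Si](CC)(CC)OC=C1[C@]2(C)O[C@@H]2C[C@H]1C3COC(C)(C)OC3 | intermediate (not isolated)
14 | (3R,5S)-5-(2,2-dimethyl-1,3-dioxan-5-yl)-3-hydroxy-2-methylcyclopent-1-ene-1-carbaldehyde | O=CC1=C(C)[C@H](O)C[C@H]1C2COC(C)(C)OC2 | intermediate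
15 | (1R,2R,3R,5S)-5-(2,2-dimethyl-1,3-dioxan-5-yl)-3-hydroxy-2-methylcyclopentane-1-carbaldehyde (CHO, CH3 and dioxanyl cis; OH trans) | O=C[C@H]1[C@@H](C)[C@H](O)C[C@H]1C2COC(C)(C)OC2 | intermediate
16 | 5-(2,2-dimethyl-1,3-dioxan-5-yl)-7-methyl-2-oxabicyclo[2.2.1]heptan-3-ol (bridged lactol of the C1 epimer of 15, anomer mixture) | OC3[C@@H]1[C@@H](C)[C@H](O3)C[C@H]1C2COC(C)(C)OC2 | intermediate (not isolated)
17 | (1R,2R,3S,4R)-4-(2,2-dimethyl-1,3-dioxan-5-yl)-3-(hydroxymethyl)-2-methylcyclopentan-1-ol | OC[C@@H]1[C@@H](C)[C@H](O)C[C@H]1C2COC(C)(C)OC2 | intermediate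
18 | oleuropein | C/C=C1\[C@@H](C(=CO[C@H]1O[C@H]2[C@@H]([C@H]([C@@H]([C@H](O2)CO)O)O)O)C(=O)OC)CC(=O)OCCc3ccc(O)c(O)c3 | starting material
19 | oleoside 11-methyl ester | C/C=C1\[C@@H](C(=CO[C@H]1O[C@H]2[C@@H]([C@H]([C@@H]([C@H](O2)CO)O)O)O)C(=O)OC)CC(=O)O | intermediate
20 | mixed acetic anhydride of 21 | C/C=C1\[C@@H](C(=CO[C@H]1O[C@H]2[C@@H]([C@H]([C@@H]([C@H](O2)COC(C)=O)OC(C)=O)OC(C)=O)OC(C)=O)C(=O)OC)CC(=O)OC(C)=O | intermediate (not isolated)
21 | 2′,3′,4′,6′-tetra-O-acetyloleoside 11-methyl ester | C/C=C1\[C@@H](C(=CO[C@H]1O[C@H]2[C@@H]([C@H]([C@@H]([C@H](O2)COC(C)=O)OC(C)=O)OC(C)=O)OC(C)=O)C(=O)OC)CC(=O)O | intermediate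
22 | bis-ester acetonide: 17 acylated at C3–O and C1–CH2–O by the acyl group of 21 | C/C=C1\[C@@H](C(=CO[C@H]1O[C@H]2[C@@H]([C@H]([C@@H]([C@H](O2)COC(C)=O)OC(C)=O)OC(C)=O)OC(C)=O)C(=O)OC)CC(=O)OC[C@@H]3[C@@H](C)[C@H](OC(=O)C[C@@H]4C(C(=O)OC)=CO[C@@H](O[C@H]5[C@@H]([C@H]([C@@H]([C@H](O5)COC(C)=O)OC(C)=O)OC(C)=O)OC(C)=O)/C4=C/C)C[C@H]3C6COC(C)(C)OC6 | intermediate
23 | bis-ester diol: 22 with free CH(CH2OH)2 | C/C=C1\[C@@H](C(=CO[C@H]1O[C@H]2[C@@H]([C@H]([C@@H]([C@H](O2)COC(C)=O)OC(C)=O)OC(C)=O)OC(C)=O)C(=O)OC)CC(=O)OC[C@@H]3[C@@H](C)[C@H](OC(=O)C[C@@H]4C(C(=O)OC)=CO[C@@H](O[C@H]5[C@@H]([C@H]([C@@H]([C@H](O5)COC(C)=O)OC(C)=O)OC(C)=O)OC(C)=O)/C4=C/C)C[C@H]3C(CO)CO | intermediate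
24 | 23 without both CO2Me groups (each arm a 4H-pyran enol ether still bearing the tetra-O-acetylglucosyl acetal) | C/C=C1\[C@@H](C=CO[C@H]1O[C@H]2[C@@H]([C@H]([C@@H]([C@H](O2)COC(C)=O)OC(C)=O)OC(C)=O)OC(C)=O)CC(=O)OC[C@@H]3[C@@H](C)[C@H](OC(=O)C[C@@H]4C=CO[C@@H](O[C@H]5[C@@H]([C@H]([C@@H]([C@H](O5)COC(C)=O)OC(C)=O)OC(C)=O)OC(C)=O)/C4=C/C)C[C@H]3C(CO)CO | intermediate (not isolated)
25 | {(1S,2R,3R,5R)-5-(1,3-dihydroxypropan-2-yl)-2-methyl-3-{[(3S,4E)-4-formyl-3-(2-oxoethyl)hex-4-enoyl]oxy}cyclopentyl}methyl (3S,4E)-4-formyl-3-(2-oxoethyl)hex-4-enoate | C/C=C(/C=O)[C@@H](CC=O)CC(=O)OC[C@@H]1[C@@H](C)[C@H](OC(=O)C[C@H](CC=O)/C(C=O)=C\C)C[C@H]1C(CO)CO | target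

## Step count and risks

Total: 14 steps. Longest linear sequence: 12 steps (steps 1–9 and 12–14, from 1 to 25). The arm acid needs two steps (10 and 11) before the union.

Least certain steps:

**Step 5 (key step).** The other aldol mode (ketone α-methylene onto the aldehyde) or intermolecular condensation of the keto aldehyde may compete, and the ketal may be lost if acid and water accumulate. Fallback, from 9 back to 11: the aldehyde alone is converted with stoichiometric pyrrolidine (K2CO3, Et2O, 0 °C) into the enamine (5R,6E)-5-(2,2-dimethyl-1,3-dioxan-5-yl)-7-(pyrrolidin-1-yl)hept-6-en-2-one F1. This is then cyclised and eliminated in a separate operation in buffered AcOH/NaOAc in aqueous THF to give 11, so that no free aldehyde is ever exposed to the cyclisation medium.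

**Step 8.** Hydrogenation of the electron-poor tetrasubstituted alkene may be slow, and iridium-hydride isomerisation of the allylic alcohol to a saturated ketone or catalyst deactivation may take over. Fallback, from 14 back to 15: 1,2-reduction (NaBH4, CeCl3·7H2O, MeOH) gives (1R,4S)-4-(2,2-dimethyl-1,3-dioxan-5-yl)-3-(hydroxymethyl)-2-methylcyclopent-2-en-1-ol F2. Its electron-rich alkene is hydrogenated with the same iridium complex under hydroxyl direction to (1R,2R,3R,4R)-4-(2,2-dimethyl-1,3-dioxan-5-yl)-3-(hydroxymethyl)-2-methylcyclopentan-1-ol F3. Selective oxidation of the primary alcohol (TEMPO, PhI(OAc)2, CH2Cl2) then returns 15.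

**Step 7.** Facial selectivity at C3 may be poor, because the controlling substituent is 1,3 to the reacting carbon, and α-attack or over-oxidation may occur. Fallback, from 12 back to 14: the unwanted epimer (3S,5S)-5-(2,2-dimethyl-1,3-dioxan-5-yl)-3-hydroxy-2-methylcyclopent-1-ene-1-carbaldehyde F4 is separated and inverted by Mitsunobu esterification (4-nitrobenzoic acid, PPh3, DIAD, THF) to (1R,4S)-4-(2,2-dimethyl-1,3-dioxan-5-yl)-3-formyl-2-methylcyclopent-2-en-1-yl 4-nitrobenzoate F5. Methanolysis (K2CO3, MeOH, 0 °C) gives 14.

**Step 6.** Proton removal may occur from the C2 methyl group and not from ring C3, and the silyl triflate may open the ketal. Fallback, from 11 directly to 14: allylic oxidation with SeO2 (cat.) and t-BuOOH in CH2Cl2. The ene reaction places selenium on C1 from the face opposite the C5 group, and the [2,3] shift delivers oxygen to ring C3 on that same face. The ring CH2 is preferred over the methyl group. This bypasses 12 and makes no new compound (F0).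

**Step 14.** The freed dialdehydes may degrade thermally or undergo aldol condensation, one of the two arms may stay masked, and acyl transfer to the free diol or ester cleavage by the hydrogencarbonate formed may occur. Fallback, from 23 back to 25: the two events are separated. LiI in refluxing EtOAc removes only the ester methyl groups to give the dicarboxylic acid F6 (23 with both CO2Me groups as CO2H). The free β-alkoxyacrylic acids are then decarboxylated and unravelled in wet DMSO at about 100 °C without added salt.

**Step 12.** Acylation of the hindered secondary hydroxyl may stay incomplete while the activated acid rearranges to an N-acylurea. Fallback, from 17 back to 22: the primary hydroxyl is acylated first with one equivalent of 21 (EDC·HCl, DMAP, −20 °C) to the mono-ester F7 (17 acylated only at C1–CH2–O). The secondary hydroxyl is then acylated with the mixed anhydride of 21 and 2,4,6-trichlorobenzoyl chloride (Et3N, then DMAP, toluene; Yamaguchi conditions).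

## Further compounds

F1 | step 5 | (5R,6E)-5-(2,2-dimethyl-1,3-dioxan-5-yl)-7-(pyrrolidin-1-yl)hept-6-en-2-one | CC(=O)CC[C@H](/C=C/N1CCCC1)C2COC(C)(C)OC2
F2 | step 8 | (1R,4S)-4-(2,2-dimethyl-1,3-dioxan-5-yl)-3-(hydroxymethyl)-2-methylcyclopent-2-en-1-ol | OCC1=C(C)[C@H](O)C[C@H]1C2COC(C)(C)OC2
F3 | step 8 | (1R,2R,3R,4R)-4-(2,2-dimethyl-1,3-dioxan-5-yl)-3-(hydroxymethyl)-2-methylcyclopentan-1-ol | OC[C@H]1[C@@H](C)[C@H](O)C[C@H]1C2COC(C)(C)OC2
F4 | step 7 | (3S,5S)-5-(2,2-dimethyl-1,3-dioxan-5-yl)-3-hydroxy-2-methylcyclopent-1-ene-1-carbaldehyde | O=CC1=C(C)[C@@H](O)C[C@H]1C2COC(C)(C)OC2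
F5 | step 7 | (1R,4S)-4-(2,2-dimethyl-1,3-dioxan-5-yl)-3-formyl-2-methylcyclopent-2-en-1-yl 4-nitrobenzoate | O=CC1=C(C)[C@H](OC(=O)c3ccc(cc3)[N+]([O-])=O)C[C@H]1C2COC(C)(C)OC2
F0 | step 6 | none | none
F6 | step 14 | dicarboxylic acid: 23 with both CO2Me groups as CO2H | C/C=C1\[C@@H](C(=CO[C@H]1O[C@H]2[C@@H]([C@H]([C@@H]([C@H](O2)COC(C)=O)OC(C)=O)OC(C)=O)OC(C)=O)C(=O)O)CC(=O)OC[C@@H]3[C@@H](C)[C@H](OC(=O)C[C@@H]4C(C(=O)O)=CO[C@@H](O[C@H]5[C@@H]([C@H]([C@@H]([C@H](O5)COC(C)=O)OC(C)=O)OC(C)=O)OC(C)=O)/C4=C/C)C[C@H]3C(CO)CO
F7 | step 12 | mono-ester: 17 acylated only at C1–CH2–O by the acyl group of 21 | C/C=C1\[C@@H](C(=CO[C@H]1O[C@H]2[C@@H]([C@H]([C@@H]([C@H](O2)COC(C)=O)OC(C)=O)OC(C)=O)OC(C)=O)C(=O)OC)CC(=O)OC[C@@H]3[C@@H](C)[C@H](O)C[C@H]3C4COC(C)(C)OC4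
A1 | alternative 1 | bis(allyl malonate) of 17 | C=CCOC(=O)CC(=O)OC[C@@H]1[C@@H](C)[C@H](OC(=O)CC(=O)OCC=C)C[C@H]1C2COC(C)(C)OC2
A2 | alternative 1 | (2E,4E)-4-(dimethoxymethyl)hexa-2,4-dienal | C/C=C(/C(OC)OC)\C=C\C=O
A3 | alternative 1 | twofold Michael adduct of A1 and A2 (malonate carbons as epimer mixtures) | C/C=C(/C(OC)OC)[C@@H](CC=O)C(C(=O)OCC=C)C(=O)OC[C@@H]1[C@@H](C)[C@H](OC(=O)C(C(=O)OCC=C)[C@H](CC=O)/C(C(OC)OC)=C\C)C[C@H]1C2COC(C)(C)OC2
A4 | alternative 2 | dimethyl 2-[(3R,4R)-3-(tert-butyldimethylsilyloxy)-4-methyl-6-oxohexylidene]malonate | O=CC[C@@H](C)[C@H](O[Si](C)(C)C(C)(C)C)CC=C(C(=O)OC)C(=O)OC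
A5 | alternative 2 | all-trans dimethyl 2-[4-(tert-butyldimethylsilyloxy)-2-formyl-3-methylcyclopentyl]malonate | O=C[C@@H]1[C@@H](C)[C@H](O[Si](C)(C)C(C)(C)C)C[C@H]1C(C(=O)OC)C(=O)OC
A6 | alternative 3 | (R)-4-(2,2-dimethyl-1,3-dioxan-5-yl)cyclopent-2-en-1-one | O=C1C=C[C@@H](C1)C2COC(C)(C)OC2
A7 | alternative 3 | all-trans 4-(2,2-dimethyl-1,3-dioxan-5-yl)-3-[(isopropoxydimethylsilyl)methyl]-2-methylcyclopentanone | CC(C)O[Si](C)(C)C[C@@H]1[C@@H](C)C(=O)C[C@H]1C2COC(C)(C)OC2
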